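The readings are simulated from invented constants, noise included.

Amounts first: the two substrates together are the limiting reagent, at 0.800 of the reagent charge.

the same everywhere: left-handed substrate 0.40 M; right-handed substrate 0.40 M; racemization catalyst 0.80 mM

| flask | reagent | free catalyst | remark | time |
|---|---|---|---|---|
| ochre | 1 M | 17 mM | run made earlier |  |
| amber | 1 M | 24 mM | run made earlier |  |
| midnight | 1.00 M | 20 mM |  | 80 min |
| autumn | 1.00 M | 30 mM |  | 80 min |

| run | time / min | left-handed product / % | right-handed product / % |
|---|---|---|---|
| ochre | 2.00 | 2.3 | 0.7 |
| ochre | 6.00 | 5.8 | 3.4 |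
| ochre | 12.0 | 10.5 | 7.8 |
| ochre | 15.0 | 12.1 | 9.5 |
| ochre | 25.0 | 16.5 | 14.8 |
| ochre | 30.0 | 18.3 | 17.4 |
| ochre | 40.0 | 21.9 | 21.1 |
| amber | 2.00 | 3.3 | 1.7 |
| amber | 6.00 | 7.6 | 5.3 |
| amber | 12.0 | 13.5 | 10.3 |
| amber | 15.0 | 15.6 | 11.9 |
| amber | 25.0 | 20.2 | 18.4 |
| amber | 30.0 | 23.5 | 21.7 |
| amber | 40.0 | 26.4 | 25.4 |

(scatter of a reading: 0.3 percentage points)

- free catalyst is single-handed; left-handed substrate and right-handed substrate are mirror images of each other, charged as a racemate, each of them at the stated concentration
- an excess is the difference of the two amounts in percent of their sum
- an excess is below zero if the other one leads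

* which one finishes higher in excess of left-handed product over right-handed product in the product ("neither" within 2 percentage points) (midnight / autumn / neither)
* excess of left-handed product over right-handed product in the product at the end, midnight
* excess of left-handed product over right-handed product in the product at the end, autumn

If each conversion takes one reagent, converting a fraction c of the substrates costs 0.800c of the reagent, so I write the speed of conversion as k times the two remaining fractions. Ochre, with 43.0 % converted at 40.0 min, gives k = 0.0176 min⁻¹. Amber, with 51.8 %, gives 0.0243 min⁻¹. Their ratio 1.38 stands near the catalyst ratio 1.41, so k goes with free catalyst.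

But the ochre readings take the lead of left-handed product from 2.7 percentage points at 12.0 min to 0.8 points at 40.0 min, so I read the lead as following fresh product. My rule is the lead time g, the lead divided by the speed of conversion. Ochre at 25.0 min reads 1.81 min, rough under a scatter of 0.3 points. The excess is then g times speed over c.

I reckon midnight at 66.2 % converted and 0.897 % excess. Autumn comes to 76.2 % and 0.681 %, a gap under 2 points.

The forecast says neither, with −0.4 % for midnight and −0.9 % for autumn: “Both are near zero, so the answer is neither”. Its signs differ from mine; its verdict does not.

Midnight ends at 0.940 % and autumn at 0.722 %, so the answer is neither. Midnight holds left-handed substrate at 16.9 % and right-handed substrate at 16.9 % at 80.0 min, and the gap between the flasks is 0.22 points, against 0.5 points in the forecast, both under 2 points. Left until 800 min, midnight has 0.754 % of the substrates unconverted, where g gives 0.00585 % and the flask stands at 0.00587 %.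

    reagent + free catalyst + left-handed substrate → free catalyst + left-handed product (k = 1.80 M⁻² min⁻¹)
    reagent + free catalyst + right-handed substrate → free catalyst + right-handed product (k = 0.660 M⁻² min⁻¹)
    left-handed substrate + racemization catalyst ⇌ right-handed substrate + racemization catalyst, rate k3*[racemization catalyst]*[left-handed substrate] forward; the back reaction follows from the equilibrium constant (k = 5300 M⁻¹ min⁻¹)
    reagent ⇌ dormant form (K = 0.190, k = 1.30 min⁻¹)
    left-handed product ⇌ right-handed product (k = 0.130 min⁻¹)

Take autumn with free catalyst at 0.0075 M: I reckon 39.8 % converted, and g gives 1.45 % excess. That flask computes to 1.48 %.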